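**Plan** (chain numbering: C1 = lactone carbonyl, C3 = enol carbon, C5 = ring CH–O, C7/C9/C11 = carbinol carbons, C12–C20 = nonyl)
- Retrosynthetic cuts, in order: lactone O–C1 (to a 5-hydroxy-3-oxo ester), C2–C3 (to a C3 aldehyde), C10–C11 (to a C3–C10 methyl ketone and decanal), C9–C10 (to a C9 nitrile and a methyl nucleophile).
- Forward: the chain is joined C3–C9 (purchased), then C10, then C11–C20, then C1–C2; the only ring, the δ-lactone, is closed last.
- Stereochemistry: C5 and C7 come with the purchased syn-acetonide. C11 is set by 1,5-anti induction from the C7 oxygen, and C9 by hydride addition to the boron aldolate chelate (1,3-syn to C11), both in one flask.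
- Enabling feature: the C7 oxygen lies β to the C9 carbonyl and is held in the C5/C7 1,3-dioxane ring. The six-membered O–B–O chelate spanning C9 and C11 is a ring absent from the target; it is formed to steer the reduction and is cleaved oxidatively afterwards.

Key step: step 2

Assumption: compound 1 (the acetonide-protected cyanomethyl statin side-chain ester) is taken as purchasable, and the 4-hydroxy-5,6-dihydro-2H-pyran-2-one is treated as the enol tautomer of the 3-oxo-δ-lactone that lactonisation delivers.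

Step 1
Reactants: 1 tert-butyl 2-[(4R,6R)-6-(cyanomethyl)-2,2-dimethyl-1,3-dioxan-4-yl]acetate
Product: 3 tert-butyl 2-[(4R,6S)-2,2-dimethyl-6-(2-oxopropyl)-1,3-dioxan-4-yl]acetate, via magnesium ketimide 2 (not isolated)
Conditions: MeMgBr, CuBr·SMe2 (cat.), THF/toluene, 0 °C to rt; then 1 M aq. HCl, 0 °C
Reagents that add atoms: methylmagnesium bromide, C[Mg]Br; water, O
Why: Grignard addition to a nitrile stops at the N-magnesio ketimine 2, which resists a second addition and is hydrolysed to the methyl ketone on cold acidic work-up; the hindered tert-butyl ester should not compete, and no stereocentre is touched (the change of descriptor from 6R to 6S is a CIP priority effect only).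

Step 2
Reactants: 3 tert-butyl 2-[(4R,6S)-2,2-dimethyl-6-(2-oxopropyl)-1,3-dioxan-4-yl]acetate; 4 decanal
Product: 7 tert-butyl 2-[(4R,6R)-6-[(2S,4S)-2,4-dihydroxytridecyl]-2,2-dimethyl-1,3-dioxan-4-yl]acetate, via boron enolate 5 (not isolated), via boron aldolate 6 (not isolated)
Conditions: c-Hex2BCl, Et3N, Et2O, −78 to 0 °C; then 4, −78 °C; then LiBH4 (THF), −78 °C; then H2O2, MeOH, pH 7 buffer, 0 °C to rt
Reagents that add atoms: none
Why: c-Hex2BCl/Et3N should enolise the methyl ketone on the CH3 side to boron enolate 5, which adds to decanal through a boat-like transition state in which the formyl C–H is hydrogen-bonded to the C7 ring oxygen (the β-oxygen held in the C5/C7 1,3-dioxane), so that the aldehyde face giving the 1,5-anti C7/C11 relationship, i.e. (S)-C11, is attacked; the closest known reaction type is the Paterson–Evans 1,5-anti boron aldol of β-alkoxy methyl ketones. The aldolate 6 is a six-membered O–B–O chelate (C9 carbonyl oxygen bound to the boron on the C11 oxygen), and external hydride from LiBH4 should attack its half-chair axially to give the 1,3-syn C9/C11 diol, i.e. (S)-C9, as in the in situ aldolate reduction of the Narasaka–Prasad type. No ring of the target is closed in this step; the chelate ring closes by coordination only and is destroyed, together with the B–C bonds, in the oxidative work-up. The step needs enolisation at C10 and not at C8, which the kinetic preference of c-Hex2BCl/Et3N for the methyl group secures, and it needs the tert-butyl ester to stay out, which holds because it is neither enolised by the boron chloride nor reduced by LiBH4 at −78 °C. The induction depends on the C7 oxygen being an alkyl-type acetal oxygen (not a silyl ether), which the purchased acetonide provides.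

Step 3
Reactants: 7 tert-butyl 2-[(4R,6R)-6-[(2S,4S)-2,4-dihydroxytridecyl]-2,2-dimethyl-1,3-dioxan-4-yl]acetate
Product: 8 tert-butyl 2-[(4R,6R)-6-{[(4S,6S)-2,2-dimethyl-6-nonyl-1,3-dioxan-4-yl]methyl}-2,2-dimethyl-1,3-dioxan-4-yl]acetate
Conditions: Me2C(OMe)2, PPTS (cat.), CH2Cl2, rt
Reagents that add atoms: 2,2-dimethoxypropane, COC(C)(C)OC
Why: Acid-catalysed transketalisation (acetonide formation) should close the syn-1,3-diol to a chair 1,3-dioxane with both substituents equatorial, while the existing syn-acetonide is already the thermodynamically preferred arrangement and stays in place.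

Step 4
Reactants: 8 tert-butyl 2-[(4R,6R)-6-{[(4S,6S)-2,2-dimethyl-6-nonyl-1,3-dioxan-4-yl]methyl}-2,2-dimethyl-1,3-dioxan-4-yl]acetate
Product: 9 2-[(4R,6R)-6-{[(4S,6S)-2,2-dimethyl-6-nonyl-1,3-dioxan-4-yl]methyl}-2,2-dimethyl-1,3-dioxan-4-yl]acetaldehyde
Conditions: i-Bu2AlH, CH2Cl2, −78 °C; then MeOH, aq. KNaC4H4O6 (potassium sodium tartrate)
Reagents that add atoms: none
Why: Partial ester reduction with i-Bu2AlH: the tetrahedral aluminium hemiacetal of the tert-butyl ester should persist at −78 °C and collapse to the aldehyde only on work-up, the ketals being inert and no stereocentre being involved.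

Step 5
Reactants: 9 2-[(4R,6R)-6-{[(4S,6S)-2,2-dimethyl-6-nonyl-1,3-dioxan-4-yl]methyl}-2,2-dimethyl-1,3-dioxan-4-yl]acetaldehyde
Product: 10 ethyl 4-[(4R,6R)-6-{[(4S,6S)-2,2-dimethyl-6-nonyl-1,3-dioxan-4-yl]methyl}-2,2-dimethyl-1,3-dioxan-4-yl]-3-oxobutanoate
Conditions: N2CHCO2Et, SnCl2 (cat.), CH2Cl2, rt
Reagents that add atoms: ethyl diazoacetate, CCOC(=O)C=[N+]=[N-]
Why: Roskamp homologation: the SnCl2-activated aldehyde is attacked by the diazo carbon, and a 1,2-hydride shift with loss of N2 should give the β-keto ester directly, the mild Lewis acid leaving both acetonides and all stereocentres untouched.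

Step 6
Reactants: 10 ethyl 4-[(4R,6R)-6-{[(4S,6S)-2,2-dimethyl-6-nonyl-1,3-dioxan-4-yl]methyl}-2,2-dimethyl-1,3-dioxan-4-yl]-3-oxobutanoate
Product: 12 (6R)-4-hydroxy-6-[(2R,4S,6S)-2,4,6-trihydroxypentadecyl]-5,6-dihydro-2H-pyran-2-one (target), via tetraol keto ester 11 (not isolated)
Conditions: AcOH/H2O (4:1), 40 °C; evaporate; then K2CO3, MeOH, 0 °C to rt; then 1 M aq. HCl to pH 3
Reagents that add atoms: none
Why: Aqueous acid hydrolyses both acetonides to tetraol 11, and under K2CO3/MeOH the β-keto ester is held as its enolate while the C5 alkoxide closes the six-membered lactone by intramolecular transesterification (6-exo-trig lactonisation of a δ-hydroxy-β-keto ester), the stabilised enolate of the β-keto lactone being the thermodynamic sink and acidification giving the enol form; the C7, C9 and C11 hydroxyls would form eight-membered or larger rings and should not compete, and no stereocentre is affected.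

**Compound list**
1 | tert-butyl 2-[(4R,6R)-6-(cyanomethyl)-2,2-dimethyl-1,3-dioxan-4-yl]acetate | N#CC[C@@H]1C[C@H](CC(=O)OC(C)(C)C)OC(C)(C)O1 | starting material
2 | tert-butyl 2-[(4R,6R)-6-[2-(bromomagnesioimino)propyl]-2,2-dimethyl-1,3-dioxan-4-yl]acetate (magnesium ketimide) | CC(=N[Mg]Br)C[C@@H]1C[C@H](CC(=O)OC(C)(C)C)OC(C)(C)O1 | intermediate
3 | tert-butyl 2-[(4R,6S)-2,2-dimethyl-6-(2-oxopropyl)-1,3-dioxan-4-yl]acetate | CC(=O)C[C@@H]1C[C@H](CC(=O)OC(C)(C)C)OC(C)(C)O1 | intermediate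
4 | decanal | CCCCCCCCCC=O | starting material
5 | tert-butyl 2-[(4R,6S)-6-{2-[(dicyclohexylboranyl)oxy]prop-2-en-1-yl}-2,2-dimethyl-1,3-dioxan-4-yl]acetate (boron enolate) | C=C(OB(C2CCCCC2)C2CCCCC2)C[C@@H]1C[C@H](CC(=O)OC(C)(C)C)OC(C)(C)O1 | intermediate
6 | tert-butyl 2-[(4R,6S)-6-{(4S)-4-[(dicyclohexylboranyl)oxy]-2-oxotridecyl}-2,2-dimethyl-1,3-dioxan-4-yl]acetate (boron aldolate) | CCCCCCCCC[C@H](OB(C2CCCCC2)C2CCCCC2)CC(=O)C[C@@H]1C[C@H](CC(=O)OC(C)(C)C)OC(C)(C)O1 | intermediate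
7 | tert-butyl 2-[(4R,6R)-6-[(2S,4S)-2,4-dihydroxytridecyl]-2,2-dimethyl-1,3-dioxan-4-yl]acetate | CCCCCCCCC[C@H](O)C[C@H](O)C[C@@H]1C[C@H](CC(=O)OC(C)(C)C)OC(C)(C)O1 | intermediate
8 | tert-butyl 2-[(4R,6R)-6-{[(4S,6S)-2,2-dimethyl-6-nonyl-1,3-dioxan-4-yl]methyl}-2,2-dimethyl-1,3-dioxan-4-yl]acetate | CCCCCCCCC[C@H]1C[C@@H](C[C@@H]2C[C@H](CC(=O)OC(C)(C)C)OC(C)(C)O2)OC(C)(C)O1 | intermediate
9 | 2-[(4R,6R)-6-{[(4S,6S)-2,2-dimethyl-6-nonyl-1,3-dioxan-4-yl]methyl}-2,2-dimethyl-1,3-dioxan-4-yl]acetaldehyde | CCCCCCCCC[C@H]1C[C@@H](C[C@@H]2C[C@H](CC=O)OC(C)(C)O2)OC(C)(C)O1 | intermediate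
10 | ethyl 4-[(4R,6R)-6-{[(4S,6S)-2,2-dimethyl-6-nonyl-1,3-dioxan-4-yl]methyl}-2,2-dimethyl-1,3-dioxan-4-yl]-3-oxobutanoate | CCCCCCCCC[C@H]1C[C@@H](C[C@@H]2C[C@H](CC(=O)CC(=O)OCC)OC(C)(C)O2)OC(C)(C)O1 | intermediate
11 | ethyl (5R,7R,9S,11S)-5,7,9,11-tetrahydroxy-3-oxoicosanoate | CCCCCCCCC[C@H](O)C[C@H](O)C[C@@H](O)C[C@@H](O)CC(=O)CC(=O)OCC | intermediate
12 | (6R)-4-hydroxy-6-[(2R,4S,6S)-2,4,6-trihydroxypentadecyl]-5,6-dihydro-2H-pyran-2-one | CCCCCCCCC[C@H](O)C[C@H](O)C[C@@H](O)C[C@@H]1CC(O)=CC(=O)O1 | target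

Total step count: 6. Longest linear sequence: 6 steps (1 to 12).

**Steps most likely to fail**

Step 1. The Grignard reagent may deprotonate the acidic CH2 next to the nitrile instead of adding to it. That would return starting material or trigger β-elimination of the ring oxygen; attack on the ester may also compete. The fallback sets out from 1 and comes back at 3. A Blaise reaction with the non-basic zinc enolate of allyl bromoacetate (Zn, BrCH2CO2CH2CH=CH2, THF, reflux) should give the enamino ester allyl (2Z)-3-amino-4-[(4R,6R)-6-(2-tert-butoxy-2-oxoethyl)-2,2-dimethyl-1,3-dioxan-4-yl]but-2-enoate F1. Brief hydrolysis with cold dilute aq. HCl should give the β-keto ester allyl 4-[(4S,6R)-6-(2-tert-butoxy-2-oxoethyl)-2,2-dimethyl-1,3-dioxan-4-yl]-3-oxobutanoate F2. Palladium-catalysed deallylation with decarboxylation (Pd(PPh3)4, morpholine, THF, rt) should then deliver methyl ketone 3 under neutral conditions.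

Step 2. Facial discrimination in the aldol addition may be insufficient when the β-oxygen is an acetonide oxygen, eroding the 1,5-anti preference, and reduction of the aldolate may be incomplete or less selective. The fallback sets out from 3 (with 4) and comes back at 7; it replaces substrate control by catalyst control at C11.
- An unselective lithium aldol (LiN(i-Pr)2, THF, −78 °C; then 4) gives the epimeric aldols tert-butyl 2-[(4R,6S)-6-(4-hydroxy-2-oxotridecyl)-2,2-dimethyl-1,3-dioxan-4-yl]acetate F3.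
- Mesylation (MsCl, Et3N, CH2Cl2, 0 °C) gives tert-butyl 2-[(4R,6S)-2,2-dimethyl-6-{4-[(methylsulfonyl)oxy]-2-oxotridecyl}-1,3-dioxan-4-yl]acetate F4.
- Elimination with DBU gives the enone tert-butyl 2-[(4R,6S)-2,2-dimethyl-6-[(3E)-2-oxotridec-3-en-1-yl]-1,3-dioxan-4-yl]acetate F5.
- Enantioselective conjugate borylation (B2pin2, CuCl, NaOt-Bu, chiral bisphosphine ligand of the antipode that delivers the (S)-C–B bond, MeOH, THF) should give tert-butyl 2-[(4R,6S)-2,2-dimethyl-6-[(4S)-2-oxo-4-(4,4,5,5-tetramethyl-1,3,2-dioxaborolan-2-yl)tridecyl]-1,3-dioxan-4-yl]acetate F6.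
- Stereoretentive oxidation (NaBO3·4H2O, THF/H2O) gives tert-butyl 2-[(4R,6S)-6-[(4S)-4-hydroxy-2-oxotridecyl]-2,2-dimethyl-1,3-dioxan-4-yl]acetate F7.
- A separate Narasaka–Prasad reduction (Et2BOMe, NaBH4, THF/MeOH, −78 °C) should then give syn-diol 7.

Step 6. During the acidic stage the liberated C7 hydroxyl may cyclise onto the C3 ketone and dehydrate to a cyclic enol ether that can no longer lactonise; decarboxylative or retro-aldol degradation during the basic stage is a second possibility. The fallback sets out from 9 and comes back at 12; it keeps C3 masked as an enol ether until the lactone is closed under neutral conditions.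
- Pinnick oxidation (NaClO2, NaH2PO4, 2-methyl-2-butene, t-BuOH/H2O) gives 2-[(4R,6R)-6-{[(4S,6S)-2,2-dimethyl-6-nonyl-1,3-dioxan-4-yl]methyl}-2,2-dimethyl-1,3-dioxan-4-yl]acetic acid F8.
- Acylation of Meldrum's acid (DCC, DMAP, CH2Cl2) gives 5-{2-[(4R,6R)-6-{[(4S,6S)-2,2-dimethyl-6-nonyl-1,3-dioxan-4-yl]methyl}-2,2-dimethyl-1,3-dioxan-4-yl]acetyl}-2,2-dimethyl-1,3-dioxane-4,6-dione F9.
- Heating in toluene containing acetone (95 °C) should give the dioxinone 6-{[(4R,6R)-6-{[(4S,6S)-2,2-dimethyl-6-nonyl-1,3-dioxan-4-yl]methyl}-2,2-dimethyl-1,3-dioxan-4-yl]methyl}-2,2-dimethyl-4H-1,3-dioxin-4-one F10.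
- AcOH/H2O should remove only the two diol acetonides to give 6-[(2R,4R,6S,8S)-2,4,6,8-tetrahydroxyheptadecyl]-2,2-dimethyl-4H-1,3-dioxin-4-one F11.
- Heating in dilute toluene (110 °C) should release acetone from the dioxinone, and the C5 hydroxyl should close the six-membered lactone to give 12.

**Further compounds**
F1 | step 1 | allyl (2Z)-3-amino-4-[(4R,6R)-6-(2-tert-butoxy-2-oxoethyl)-2,2-dimethyl-1,3-dioxan-4-yl]but-2-enoate | C=CCOC(=O)/C=C(\N)C[C@@H]1C[C@H](CC(=O)OC(C)(C)C)OC(C)(C)O1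
F2 | step 1 | allyl 4-[(4S,6R)-6-(2-tert-butoxy-2-oxoethyl)-2,2-dimethyl-1,3-dioxan-4-yl]-3-oxobutanoate | C=CCOC(=O)CC(=O)C[C@@H]1C[C@H](CC(=O)OC(C)(C)C)OC(C)(C)O1
F3 | step 2 | tert-butyl 2-[(4R,6S)-6-(4-hydroxy-2-oxotridecyl)-2,2-dimethyl-1,3-dioxan-4-yl]acetate (both C4 epimers of the side chain) | CCCCCCCCCC(O)CC(=O)C[C@@H]1C[C@H](CC(=O)OC(C)(C)C)OC(C)(C)O1
F4 | step 2 | tert-butyl 2-[(4R,6S)-2,2-dimethyl-6-{4-[(methylsulfonyl)oxy]-2-oxotridecyl}-1,3-dioxan-4-yl]acetate (both epimers) | CCCCCCCCCC(OS(C)(=O)=O)CC(=O)C[C@@H]1C[C@H](CC(=O)OC(C)(C)C)OC(C)(C)O1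
F5 | step 2 | tert-butyl 2-[(4R,6S)-2,2-dimethyl-6-[(3E)-2-oxotridec-3-en-1-yl]-1,3-dioxan-4-yl]acetate | CCCCCCCCC/C=C/C(=O)C[C@@H]1C[C@H](CC(=O)OC(C)(C)C)OC(C)(C)O1
F6 | step 2 | tert-butyl 2-[(4R,6S)-2,2-dimethyl-6-[(4S)-2-oxo-4-(4,4,5,5-tetramethyl-1,3,2-dioxaborolan-2-yl)tridecyl]-1,3-dioxan-4-yl]acetate | CCCCCCCCC[C@H](B2OC(C)(C)C(C)(C)O2)CC(=O)C[C@@H]1C[C@H](CC(=O)OC(C)(C)C)OC(C)(C)O1
F7 | step 2 | tert-butyl 2-[(4R,6S)-6-[(4S)-4-hydroxy-2-oxotridecyl]-2,2-dimethyl-1,3-dioxan-4-yl]acetate | CCCCCCCCC[C@H](O)CC(=O)C[C@@H]1C[C@H](CC(=O)OC(C)(C)C)OC(C)(C)O1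
F8 | step 6 | 2-[(4R,6R)-6-{[(4S,6S)-2,2-dimethyl-6-nonyl-1,3-dioxan-4-yl]methyl}-2,2-dimethyl-1,3-dioxan-4-yl]acetic acid | CCCCCCCCC[C@H]1C[C@@H](C[C@@H]2C[C@H](CC(=O)O)OC(C)(C)O2)OC(C)(C)O1
F9 | step 6 | 5-{2-[(4R,6R)-6-{[(4S,6S)-2,2-dimethyl-6-nonyl-1,3-dioxan-4-yl]methyl}-2,2-dimethyl-1,3-dioxan-4-yl]acetyl}-2,2-dimethyl-1,3-dioxane-4,6-dione | CCCCCCCCC[C@H]1C[C@@H](C[C@@H]2C[C@H](CC(=O)C3C(=O)OC(C)(C)OC3=O)OC(C)(C)O2)OC(C)(C)O1
F10 | step 6 | 6-{[(4R,6R)-6-{[(4S,6S)-2,2-dimethyl-6-nonyl-1,3-dioxan-4-yl]methyl}-2,2-dimethyl-1,3-dioxan-4-yl]methyl}-2,2-dimethyl-4H-1,3-dioxin-4-one | CCCCCCCCC[C@H]1C[C@@H](C[C@@H]2C[C@H](CC3=CC(=O)OC(C)(C)O3)OC(C)(C)O2)OC(C)(C)O1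
F11 | step 6 | 6-[(2R,4R,6S,8S)-2,4,6,8-tetrahydroxyheptadecyl]-2,2-dimethyl-4H-1,3-dioxin-4-one | CCCCCCCCC[C@H](O)C[C@H](O)C[C@@H](O)C[C@@H](O)CC1=CC(=O)OC(C)(C)O1
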